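Target divided by starting material reads steady late in the alder run, within the scatter. Call this the held ratio ρ, target over starting material once the rise is over: 0.408, read from 12.0 h onward.

the same everywhere: starting material 0.50 M; gas 78 mM (held)
- alder: second substrate 0.40 equiv; run made earlier
- flask: second substrate 0.200 equiv; time 12 d

alder run (percent of the starting material charged)

| time / h | target / % | starting material / % |
|---|---|---|
| 2.50 | 24.7 | 77.3 |
| 4.00 | 25.7 | 74.0 |
| 5.00 | 26.9 | 71.9 |
| 8.00 | 29.2 | 71.4 |
| 12.0 | 29.0 | 70.2 |
| 20.0 | 28.4 | 70.0 |
| 30.0 | 28.4 | 69.9 |

(standard deviation of a reading: 0.5 percentage points)

- at the start none of the gas is in solution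

- time, not beyond 12 d, at which the flask holds most target
- the amount of target, in percent of the starting material charged, at that time
- the first time at which target reaches 15%, in the same percent

Take the main step first: starting material and gas go reversibly to target. Gas is held, so the step is pseudo-first-order, and ρ, a reading, puts the flask's plateau at ρ/(1+ρ) = 29.0%. The first alder reading gives a time constant τ of 1.31 h; taken over unchanged, it has target in the flask reach 15% near 0.954 h.

Now add second substrate. This reckoning leaves the plateau unchanged, a judgement that the alder run cannot test: second substrate is taken to use up gas, which is replaced, and not to enter target. Were it built into target, the flask's 0.200 equiv would hold target lower than that plateau.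

Last comes the slow loss. At 30.0 h in the alder run, target and starting material together read 1.7 percentage points short, each reading good to 0.5 points. Taken as a steady fractional loss r, that shortfall divided by the same time, it puts the flask's maximum at τ ln(1/(τr)) = 0.393 d, holding 28.8%.

The forecast gives 15.5% at 0.8 d, and 15% at 5 h, on the ground “I read this as a reversible addition”. Its plateau moves with the charge of second substrate; the reckoning above does not.

The flask gives 29.1% at 0.446 d, and 15% at 1.10 h.

    second substrate + partner ⇌ second product (K = 110 /M, k = 0.120 /M/min)
    gas ⇌ partner, rate k2*(csat - [partner]) (kL = 0.0950 /min)
    2 starting material → self-condensation product (k = 1.60 × 10⁻⁵ /M/min)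
    starting material + partner ⇌ target (K = 5.30 /M, k = 0.0710 /M/min)

The flask's best target is more than the 0.200 equiv of second substrate charged. At that time ρ times its 70.4% of starting material gives 28.7%, while 10.6% of second substrate's own charge is left and second product stands at 0.0894 M. The neighbouring flask, the same charge left until 3.0 d, holds 68.3% starting material. There ρ gives 27.9% target, and that flask holds 28.3%.

The data are simulated with made-up constants.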